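The green flask levels off higher than the teal flask, at a mean of 21.4% of the substrate G as product Q against 13.9%, with the reagent E charged at 1.2 M against 0.80 M. L is a second substrate that also takes E and gives D. Z is the catalyst, and J and X are forms it can turn into.

all flasks: temperature 70 °C

| charge | G | E | L | Z | remark | time |
|---|---|---|---|---|---|---|
| green | 1 M | 1.2 M | 1 M | 1 mM | the very flask that is asked about, followed so far |  |
| teal | 1 M | 0.80 M | 1 M | 1 mM | run made earlier |  |
| flask | 1.0 M | 1.20 M | 1.00 M | 1.0 mM |  | 12 h |

| run | time / min | Q / % |
|---|---|---|
| green | 120 | 21.5 |
| green | 240 | 21.6 |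
| green | 300 | 21.0 |
| green | 480 | 21.5 |
| teal | 4.00 | 13.3 |
| teal | 10.0 | 14.0 |
| teal | 20.0 | 13.9 |
| teal | 30.0 | 14.3 |

(scatter of a reading: 0.5 percentage points)

- removed Q is counted in
- steps under discussion: G + E + Z -> Z + Q; L + E + Z -> Z + D; 2 Z -> J; Z -> X
- the earlier runs do not show what temperature does; that part of a forecast is a guess
- additions bring no volume worth counting

- autumn: change nothing and wait 4.0 h more
- dusk: at 12 h add Z, 100% of the amount charged, then wait 4.0 h
- noon: at 12 h take out 90% of the Q then present, then wait 4.0 h
- spring: at 12 h raise the temperature by 25 K, then wait 4.0 h
- summer: at 12 h add E, 50.0% of the amount charged, then wait 4.0 h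

- Q, in percent of the G first charged, at 12 h
- which option adds most Q ("none" when 2 percentage points or less is all one gets) (autumn / dusk / noon / spring / summer / none)
- Q present, with what was taken out counted in, in percent of the G first charged, after noon
- Q present, with what was taken out counted in, in percent of the G first charged, after spring

In slow motion, the first instants have Z at its charge, with G and L competing for E. Teal already shows 13.3% at 4.00 min, against its plateau of 13.9%, so the working phase of teal lasts minutes.

In the middle, Z leaves by pairing into J and by turning into X. Neither step involves G, L or E, so equal charges of Z should give green and teal the same Z summed over time.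

At the end the readings are flat: green shows 21.5% at 120 min and 21.5% at 480 min, a gap within the scatter of 0.5 percentage points.

The useful count is therefore the fraction of G left and not the fraction made, since G falls pseudo-first-order at given E and Z. Green gives 0.201 L mol⁻¹ for the reach, meaning the logarithm of one over the fraction of G left at the plateau, per unit of E charged. Teal reads 0.187 L mol⁻¹. My own reckoning carries teal's reach to the E of the asked flask and gets 20.1%, while green's own readings, the same flask, give 21.4%. I commit to the latter for 12 h. If the flat readings mean that Z has left, a restart needs new Z, but the size of the gain needs the E left, and these readings show Q and not E.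

The forecast gives 21.4%, names dusk, and holds Q at 21.5% after noon and 21.5% after spring. Its ground is that “Both runs instead fit a fixed catalyst lifetime”. It expects about 0.25 M of E left and a gain of about 6 points.

The flask gives 20.8%, with dusk best at 13 points, and 20.8% after noon and 20.8% after spring.

    G + E + Z → Z + Q (k = 3.00 L² mol⁻² s⁻¹, Ea = 41.0 kJ mol⁻¹)
    L + E + Z → Z + D (k = 1.80 L² mol⁻² s⁻¹, Ea = 44.0 kJ mol⁻¹)
    2 Z → J (k = 10.0 L mol⁻¹ s⁻¹, Ea = 52.0 kJ mol⁻¹)
    Z → X (k = 0.00550 s⁻¹, Ea = 107 kJ mol⁻¹)
    (constants at 70 °C)

At 72.0 min the asked flask already holds Z at 0%, and at 12 h it keeps 0.861 M of E, against the forecast's 0.25 M. Dusk adds 100% of the Z charged, so reach times that E, applied to the G left, reckons a gain of 13 points. Z summed over time goes as the logarithm of one plus 2k₃[Z]₀/k₄. A neighbour charged with a quarter of the Z therefore has 0.422 of the reach, which gives 9.65% of Q. The simulated neighbour stands at 10.2%, with Z at 0% and 86% of its E left.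

The data were generated by integration with made-up constants; scatter was added.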